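**Strategy.** The route rests on opening ring C of the lower (epigallocatechin) unit at C2–C3 and C4–C4a. C2 is an acetal-level carbon bound to O1, and C4a is an ortho carbon of the phloroglucinol ring A, activated by O1, O5 and O7; a two-carbon enediol unit (C3–C4) is inserted between them. The key step is an enantioselective cationic [4+2] annulation of an O-aryl oxocarbenium ion (C4a=C8a–O1+=C2), released from a symmetric diaryl acetal of 3,4,5-tris(benzyloxy)benzaldehyde, with (Z)-1,2-bis(silyloxy)ethene; it closes ring C and sets C2 and C3. The surplus C4 oxygen is then removed, the liquiritigenin-derived flavan-4-yl cation is attached at C8, and hydrogenolysis frees the phenols.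

Key step: step 3

Remark 1: commercial liquiritigenin is taken to be the natural (2S) enantiomer in high enantiomeric purity.
Remark 2: the sense of induction of the squaramide catalyst in step 3 cannot be predicted with confidence; the antipode that gives the (2R) series is meant.
Remark 3: flavan numbering is used throughout (O1, C2, C3, C4, C4a, C5 to C8, C8a; the aryl ring at C2 is ring B).

Step 1
Reactants: 1 3,4,5-tris(benzyloxy)benzaldehyde; 2 3,5-bis(benzyloxy)phenol (2.2 equiv)
Product: 4 3,4,5-tris(benzyloxy)benzaldehyde bis[3,5-bis(benzyloxy)phenyl] acetal, via benzal chloride 3 (not isolated)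
Conditions: SOCl2, Me2NCHO (cat.), CH2Cl2, 0 °C → rt, evaporate; then 2, NaH, THF/Me2NCHO, 0 °C → rt
Reagents that add atoms: none
Why: Deoxodichlorination of the electron-rich aldehyde by SOCl2 under Vilsmeier-type catalysis should give benzal chloride 3, whose two SN1-active chlorides are replaced in turn by the hard phenoxide oxygen of 2 (Williamson-type O-alkylation, as in the alkoxymethylation of phloroglucinol phenols) to give a symmetric diaryl acetal without any stereocentre.

Step 2
Reactants: 5 (tert-butyldimethylsilyloxy)acetaldehyde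
Product: 6 (Z)-1,2-bis(tert-butyldimethylsilyloxy)ethene
Conditions: t-BuMe2SiOTf, Et3N, CH2Cl2, 0 °C → rt
Reagents that add atoms: tert-butyldimethylsilyl triflate, CC(C)(C)[Si](C)(C)OS(=O)(=O)C(F)(F)F
Why: Soft enolisation with O-silylation (silyl enol ether formation) should give the enediol bis-silyl ether, the (Z)-isomer being favoured by the cis effect of 1,2-dioxygenated alkenes; the alkene geometry is the only stereochemical element.

Step 3
Reactants: 4 3,4,5-tris(benzyloxy)benzaldehyde bis[3,5-bis(benzyloxy)phenyl] acetal; 6 (Z)-1,2-bis(tert-butyldimethylsilyloxy)ethene (3 equiv)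
Product: 8 (2R,3S,4R)-5,7-bis(benzyloxy)-3,4-bis(tert-butyldimethylsilyloxy)-2-[3,4,5-tris(benzyloxy)phenyl]chromane (all-cis), via oxocarbenium triflate 7 (not isolated)
Conditions: 3-{[3,5-bis(trifluoromethyl)phenyl]amino}-4-({3,3-dimethyl-1-oxo-1-[2-(phenanthren-9-yl)pyrrolidin-1-yl]butan-2-yl}amino)cyclobut-3-ene-1,2-dione (10 mol %; the unlike diastereomer, enantiomer chosen for the configuration of 8), t-BuMe2SiOTf (20 mol %), toluene, 0.02 M in 4, −78 → −50 °C; Et3N quench
Reagents that add atoms: none
Why: Proposed new method: t-BuMe2SiOTf, made more Lewis acidic by hydrogen bonding of its triflate to the squaramide, silylates one aryloxy oxygen of 4 and releases the (E)-O-aryl oxocarbenium ion 7 as a catalyst-bound chiral ion pair; this cationic 2-oxadiene (C4a=C8a–O1+=C2) takes up the electron-rich alkene 6 in a polar, asynchronous [4+2] process in which C3 bonds to C2 first and the resulting C4 silyloxocarbenium ion is captured by C4a, the proton lost on rearomatisation returning the leaving group as phenol 2 and regenerating the silyl triflate. The closest known reaction types are the SnCl4-promoted oxa-Povarov reaction of aryl oxocarbenium ions with alkenes, which is racemic, and the enantioselective Mukaiyama-type addition of silyl enol ethers to acetal-derived oxocarbenium ions under hydrogen-bond-donor/silyl triflate co-catalysis; an enantioselective annulation of this kind with an enediol ether has not been shown. Ring C closes as a formal [4+2] cycloaddition, in the stepwise limit by 6-exo-trig Friedel–Crafts attack of C4a on the C4 silyloxocarbenium carbon. C2 is set by the face of the oxocarbenium carbon left open in the squaramide-bound ion pair (catalyst control), the 2,3-cis relation by the endo approach of the (Z)-alkene, whose oxygen atoms lie under the cationic O1=C2 unit while the aryl group at C2 sits outside on the (E)-oxocarbenium ion, and C4 follows from the alkene geometry and is erased in step 4. The step needs ionisation in one direction only, which the symmetric diaryl acetal secures because either aryloxy group leaves to give the same cation; it needs no regiocontrol in the ring closure, because the two ortho carbons of the 3,5-bis(benzyloxy)phenoxy group are equivalent and each lies ortho or para to three oxygens; and it needs capture of 7 by 6 and not by an arene, which the higher nucleophilicity of the enol ether, its excess and the high dilution of 4 should secure.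

Step 4
Reactants: 8 (2R,3S,4R)-5,7-bis(benzyloxy)-3,4-bis(tert-butyldimethylsilyloxy)-2-[3,4,5-tris(benzyloxy)phenyl]chromane
Product: 10 (2R,3R)-5,7-bis(benzyloxy)-2-[3,4,5-tris(benzyloxy)phenyl]chroman-3-ol (penta-O-benzyl-(−)-epigallocatechin), via 3-O-silyl ether 9 (not isolated)
Conditions: Et3SiH (10 equiv), Et3SiOTf (10 mol %), CH2Cl2, −78 → −40 °C; then pyridine, HF·pyridine, THF, 0 °C → rt
Reagents that add atoms: none
Why: Silyl-triflate-catalysed ionisation of the benzylic C4–OSi bond (cation stabilised by O1, O5 and O7) and hydride transfer from Et3SiH (ionic hydrogenation) should turn C4 into CH2 whichever C4 epimer is present and leave C2 and C3 untouched, and fluoride desilylation with HF·pyridine then frees the secondary 3-OH; no stereocentre is set.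

Step 5
Reactants: 11 (2S)-liquiritigenin [(2S)-7-hydroxy-2-(4-hydroxyphenyl)chroman-4-one]
Product: 12 (2S)-7-(benzyloxy)-2-[4-(benzyloxy)phenyl]chroman-4-one
Conditions: BnOH, PPh3, DIAD, THF, 0 °C → rt
Reagents that add atoms: benzyl alcohol, OCc1ccccc1
Why: Mitsunobu etherification of both phenols with benzyl alcohol runs under essentially neutral conditions and so should avoid the base-induced retro-oxa-Michael opening to the chalcone that would racemise C2 of the flavanone.

Step 6
Reactants: 12 (2S)-7-(benzyloxy)-2-[4-(benzyloxy)phenyl]chroman-4-one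
Product: 13 (2S,4S)-7-(benzyloxy)-2-[4-(benzyloxy)phenyl]chroman-4-ol (2,4-cis)
Conditions: NaBH4, THF/MeOH, 0 °C
Reagents that add atoms: none
Why: Borohydride reduction of the flavanone carbonyl, with axial hydride delivery expected to give the 2,4-cis alcohol (4S); this centre is ionised again in step 7, so its configuration is of no consequence.

Step 7
Reactants: 13 (2S,4S)-7-(benzyloxy)-2-[4-(benzyloxy)phenyl]chroman-4-ol; 10 (2R,3R)-5,7-bis(benzyloxy)-2-[3,4,5-tris(benzyloxy)phenyl]chroman-3-ol (3 equiv, excess recovered)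
Product: 14 (2R,3R)-5,7-bis(benzyloxy)-8-{(2S,4R)-7-(benzyloxy)-2-[4-(benzyloxy)phenyl]chroman-4-yl}-2-[3,4,5-tris(benzyloxy)phenyl]chroman-3-ol
Conditions: Me3SiOTf (0.2 equiv), 4 Å molecular sieves, CH2Cl2, −78 → −40 °C, slow addition of 13; Et3N quench
Reagents that add atoms: none
Why: Dehydrative Friedel–Crafts alkylation through the flavan-4-yl cation (SN1, stabilised by O1 and the 7-benzyloxy group), in which the 4-hydroxyl of 13 leaves as water that the sieves take up: benzylated flavan-3-ols react at C8, which is flanked by O1 and only one benzyloxy group and is less hindered than C6, and axial attack on the half-chair cation with the C2 aryl group equatorial should place the incoming ring trans to it, setting the new C4 centre as 4R.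

Step 8
Reactants: 14 (2R,3R)-5,7-bis(benzyloxy)-8-{(2S,4R)-7-(benzyloxy)-2-[4-(benzyloxy)phenyl]chroman-4-yl}-2-[3,4,5-tris(benzyloxy)phenyl]chroman-3-ol
Product: 15 (2R,3R)-8-[(2S,4R)-7-hydroxy-2-(4-hydroxyphenyl)chroman-4-yl]-2-(3,4,5-trihydroxyphenyl)chromane-3,5,7-triol (CNP0220331.1)
Conditions: H2 (1 atm), Pd(OH)2/C, THF/MeOH, rt; filtration under argon
Reagents that add atoms: none
Why: Catalytic hydrogenolysis of the seven benzyl ethers over Pd(OH)2 on carbon, under which the ring C ethers and the C4–C8 bond of this 5-deoxy upper unit are expected to survive; no stereocentre is touched.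

**Compound list**

1 | 3,4,5-tris(benzyloxy)benzaldehyde | O=Cc1cc(OCc2ccccc2)c(OCc2ccccc2)c(OCc2ccccc2)c1 | starting material
2 | 3,5-bis(benzyloxy)phenol | Oc1cc(OCc2ccccc2)cc(OCc2ccccc2)c1 | starting material
3 | 3,4,5-tris(benzyloxy)benzal chloride [1,2,3-tris(benzyloxy)-5-(dichloromethyl)benzene] | ClC(Cl)c1cc(OCc2ccccc2)c(OCc2ccccc2)c(OCc2ccccc2)c1 | intermediate
4 | 3,4,5-tris(benzyloxy)benzaldehyde bis[3,5-bis(benzyloxy)phenyl] acetal | C(Oc1cc(OCc2ccccc2)cc(OCc2ccccc2)c1)(Oc1cc(OCc2ccccc2)cc(OCc2ccccc2)c1)c1cc(OCc2ccccc2)c(OCc2ccccc2)c(OCc2ccccc2)c1 | intermediate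
5 | (tert-butyldimethylsilyloxy)acetaldehyde | CC(C)(C)[Si](C)(C)OCC=O | starting material
6 | (Z)-1,2-bis(tert-butyldimethylsilyloxy)ethene | CC(C)(C)[Si](C)(C)O/C=C\O[Si](C)(C)C(C)(C)C | intermediate
7 | (E)-O-[3,5-bis(benzyloxy)phenyl] oxocarbenium triflate of 3,4,5-tris(benzyloxy)benzaldehyde | C(c1ccccc1)Oc1cc(OCc2ccccc2)cc(c1)/[O+]=C/c1cc(OCc2ccccc2)c(OCc2ccccc2)c(OCc2ccccc2)c1.[O-]S(=O)(=O)C(F)(F)F | intermediate
8 | (2R,3S,4R)-5,7-bis(benzyloxy)-3,4-bis(tert-butyldimethylsilyloxy)-2-[3,4,5-tris(benzyloxy)phenyl]chromane (2,3-cis, 3,4-cis) | C(c1ccccc1)Oc1cc(OCc2ccccc2)c2c(c1)O[C@H](c1cc(OCc3ccccc3)c(OCc3ccccc3)c(OCc3ccccc3)c1)[C@H](O[Si](C)(C)C(C)(C)C)[C@@H]2O[Si](C)(C)C(C)(C)C | intermediate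
9 | (2R,3R)-5,7-bis(benzyloxy)-3-(tert-butyldimethylsilyloxy)-2-[3,4,5-tris(benzyloxy)phenyl]chromane | C(c1ccccc1)Oc1cc(OCc2ccccc2)c2c(c1)O[C@H](c1cc(OCc3ccccc3)c(OCc3ccccc3)c(OCc3ccccc3)c1)[C@H](O[Si](C)(C)C(C)(C)C)C2 | intermediate
10 | (2R,3R)-5,7-bis(benzyloxy)-2-[3,4,5-tris(benzyloxy)phenyl]chroman-3-ol (penta-O-benzyl-(−)-epigallocatechin) | C(c1ccccc1)Oc1cc(OCc2ccccc2)c2c(c1)O[C@H](c1cc(OCc3ccccc3)c(OCc3ccccc3)c(OCc3ccccc3)c1)[C@H](O)C2 | intermediate
11 | (2S)-liquiritigenin [(2S)-7-hydroxy-2-(4-hydroxyphenyl)chroman-4-one] | Oc1ccc([C@@H]2CC(=O)c3ccc(O)cc3O2)cc1 | starting material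
12 | (2S)-7-(benzyloxy)-2-[4-(benzyloxy)phenyl]chroman-4-one | C(c5ccccc5)Oc1ccc([C@@H]2CC(=O)c3ccc(OCc5ccccc5)cc3O2)cc1 | intermediate
13 | (2S,4S)-7-(benzyloxy)-2-[4-(benzyloxy)phenyl]chroman-4-ol | C(c5ccccc5)Oc1ccc([C@@H]2C[C@H](O)c3ccc(OCc5ccccc5)cc3O2)cc1 | intermediate
14 | (2R,3R)-5,7-bis(benzyloxy)-8-{(2S,4R)-7-(benzyloxy)-2-[4-(benzyloxy)phenyl]chroman-4-yl}-2-[3,4,5-tris(benzyloxy)phenyl]chroman-3-ol | C(c5ccccc5)Oc1ccc([C@@H]2C[C@@H](c3c(OCc5ccccc5)cc(OCc5ccccc5)c4c3O[C@H](c3cc(OCc5ccccc5)c(OCc5ccccc5)c(OCc5ccccc5)c3)[C@H](O)C4)c3ccc(OCc5ccccc5)cc3O2)cc1 | intermediate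
15 | (2R,3R)-8-[(2S,4R)-7-hydroxy-2-(4-hydroxyphenyl)chroman-4-yl]-2-(3,4,5-trihydroxyphenyl)chromane-3,5,7-triol | Oc1ccc([C@@H]2C[C@@H](c3c(O)cc(O)c4c3O[C@H](c3cc(O)c(O)c(O)c3)[C@H](O)C4)c3ccc(O)cc3O2)cc1 | target

**Step count.** Total: 8 steps. Longest linear sequence: 5 steps (steps 1, 3, 4, 7, 8).

**Steps most likely to fail**

1. Step 3 (proposed new method). What may go wrong: poor facial selectivity within the chiral ion pair (low enantiomeric excess), exo instead of endo approach of 6, or loss of silyl triflate turnover through protodesilylation of 6 by triflic acid. Fallback with known chemistry, setting out from 4 and 6 and coming back at 10: the annulation is promoted by stoichiometric SnCl4 in CH2Cl2 at −78 °C without a chiral catalyst (the established racemic oxa-Povarov conditions). This should give the racemic cycloadduct, that is 8 together with its (2S,3R,4S) enantiomer F1. The conditions of step 4 convert it, by way of 9 and the enantiomeric silyl ether F2, into the racemic alcohol, that is 10 together with its (2S,3S) enantiomer F3. Oxidation with the periodinane DMP (1,1,1-triacetoxy-1,1-dihydro-1,2-benziodoxol-3(1H)-one) gives the racemic flavan-3-one F4. LiBH(s-Bu)3 at −78 °C then returns the 2,3-cis alcohol by hydride attack anti to the C2 aryl group, the established passage from the catechin to the epicatechin series, so that the cis relation no longer depends on the endo/exo outcome. Preparative chromatography on a chiral stationary phase then gives 10.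

2. Step 7. What may go wrong: self-condensation of the flavan-4-yl cation with the resorcinol-type ring A of a second molecule of 13, attack at C6 instead of C8, or attack syn to the C2 aryl group giving the 2,4-cis epimer. Fallback, setting out from 13 and coming back at 14: 13 is converted with benzyl mercaptan and ZnI2 (cat.) in CH2Cl2 into the isolable 4-benzylsulfanylflavan F5 (C4 epimers). F5 is then activated with AgBF4 in THF at 0 °C in the presence of excess 10. This thiophilic activation under essentially neutral conditions releases the same cation slowly and without a strong acid, which should suppress oligomerisation and favour the kinetic axial (trans) attack at C8.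

3. Step 4. What may go wrong: the C4 cation is captured by the electron-rich ring A of a second molecule (the process by which proanthocyanidins oligomerise), or it loses H3 to give the 3-silyloxyflav-3-ene, which erodes C3. Fallback, setting out from 8 and coming back at 10, replacing the cation by a radical: Bu4NF in THF removes both silyl groups to give the all-cis diol F6. 1,1'-Thiocarbonyldiimidazole in toluene at 80 °C closes the cyclic thionocarbonate F7. Bu3SnH with azobis(isobutyronitrile) in toluene at 90 °C then cleaves the benzylic C4–O bond through the benzylic radical (Barton–McCombie-type deoxygenation), and K2CO3/MeOH frees the 3-OH to give 10.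

**Further compounds**

F1 | step 3 | (2S,3R,4S)-5,7-bis(benzyloxy)-3,4-bis(tert-butyldimethylsilyloxy)-2-[3,4,5-tris(benzyloxy)phenyl]chromane (enantiomer of 8) | C(c1ccccc1)Oc1cc(OCc2ccccc2)c2c(c1)O[C@@H](c1cc(OCc3ccccc3)c(OCc3ccccc3)c(OCc3ccccc3)c1)[C@@H](O[Si](C)(C)C(C)(C)C)[C@H]2O[Si](C)(C)C(C)(C)C
F2 | step 3 | (2S,3S)-5,7-bis(benzyloxy)-3-(tert-butyldimethylsilyloxy)-2-[3,4,5-tris(benzyloxy)phenyl]chromane (enantiomer of 9) | C(c1ccccc1)Oc1cc(OCc2ccccc2)c2c(c1)O[C@@H](c1cc(OCc3ccccc3)c(OCc3ccccc3)c(OCc3ccccc3)c1)[C@@H](O[Si](C)(C)C(C)(C)C)C2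
F3 | step 3 | (2S,3S)-5,7-bis(benzyloxy)-2-[3,4,5-tris(benzyloxy)phenyl]chroman-3-ol (enantiomer of 10) | C(c1ccccc1)Oc1cc(OCc2ccccc2)c2c(c1)O[C@@H](c1cc(OCc3ccccc3)c(OCc3ccccc3)c(OCc3ccccc3)c1)[C@@H](O)C2
F4 | step 3 | racemic 5,7-bis(benzyloxy)-2-[3,4,5-tris(benzyloxy)phenyl]chroman-3-one | C(c1ccccc1)Oc1cc(OCc2ccccc2)c2c(c1)OC(c1cc(OCc3ccccc3)c(OCc3ccccc3)c(OCc3ccccc3)c1)C(=O)C2
F5 | step 7 | (2S)-7-(benzyloxy)-2-[4-(benzyloxy)phenyl]-4-(benzylsulfanyl)chromane (C4 epimers) | C(c5ccccc5)Oc1ccc([C@@H]2CC(SCc5ccccc5)c3ccc(OCc5ccccc5)cc3O2)cc1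
F6 | step 4 | (2R,3R,4R)-5,7-bis(benzyloxy)-2-[3,4,5-tris(benzyloxy)phenyl]chromane-3,4-diol (all-cis) | C(c1ccccc1)Oc1cc(OCc2ccccc2)c2c(c1)O[C@H](c1cc(OCc3ccccc3)c(OCc3ccccc3)c(OCc3ccccc3)c1)[C@H](O)[C@@H]2O
F7 | step 4 | cyclic 3,4-thionocarbonate of F6 | C(c1ccccc1)Oc1cc(OCc2ccccc2)c2c(c1)O[C@H](c1cc(OCc3ccccc3)c(OCc3ccccc3)c(OCc3ccccc3)c1)[C@@H]3OC(=S)O[C@H]23
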